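**Strategy.** The route rests on closing ring B last, across C8–C9 (labdane numbering). A monocyclic ring-A precursor already carries C4, C5 and C10. C5 bears a 3-oxobutyl chain ending in the C8 methyl ketone. C10 bears a vinyl sulfone whose β-carbon is C9 and whose α-carbon (C11) already holds the C12–C15 chain from (R)-methylsuccinate. SmI2 turns the ketone into a ketyl that adds 6-exo to C9, creating the C8 tertiary carbinol and the C9 methine, trans to each other, in one operation. The step exploits the 1,2-relationship of the C8 carbinol and C9 in ring B; the sulfone is then removed tracelessly.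

Key step: step 13

Remark on the chemistry: all carbons are numbered as in labdane (C1–C20). The target is taken as the (4S,5S,8S,9S,10R,13S) enantiomer drawn, an ent-labdane 18-angelate 15-hydrogen malonate.

Step 1
Reactants: 1 3-methylbut-3-en-2-one; 2 triisopropylsilyl trifluoromethanesulfonate
Product: 3 3-methyl-2-[(triisopropylsilyl)oxy]buta-1,3-diene
Conditions: Et3N, CH2Cl2, 0 °C
Reagents that add atoms: 2 triisopropylsilyl trifluoromethanesulfonate CC(C)[Si](C(C)C)(C(C)C)OS(=O)(=O)C(F)(F)F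
Why: Soft enolisation (O-silylation of the enone, then deprotonation of the acetyl methyl by Et3N) should give the cross-conjugated 2-silyloxy diene; no stereocenter is formed.

Step 2
Reactants: 3 3-methyl-2-[(triisopropylsilyl)oxy]buta-1,3-diene; 4 methacrolein
Product: 5 (R)-1,3-dimethyl-4-[(triisopropylsilyl)oxy]cyclohex-3-ene-1-carbaldehyde
Conditions: (R)-3,3-diphenyl-1-(o-tolyl)tetrahydro-1H,3H-pyrrolo[1,2-c][1,3,2]oxazaborole (20 mol %), HNTf2 (18 mol %), CH2Cl2, −78 °C
Reagents that add atoms: 4 methacrolein CC(=C)C=O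
Why: Catalytic enantioselective Diels–Alder reaction of a 2-substituted acrolein under a chiral oxazaborolidinium Lewis acid: the silyloxy group directs the "para" regiochemistry and the catalyst shields one face of the bound enal, setting the quaternary C10 as (R); if the sense of induction proves opposite for this diene, the antipodal catalyst is used.

Step 3
Reactants: 5 (R)-1,3-dimethyl-4-[(triisopropylsilyl)oxy]cyclohex-3-ene-1-carbaldehyde
Product: 6 (R)-1,3-dimethyl-4-oxocyclohex-2-ene-1-carbaldehyde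
Conditions: Pd(OAc)2 (1.1 equiv), MeCN, 40 °C
Reagents that add atoms: none
Why: Saegusa–Ito oxidation: the palladium enolate at C4 should undergo β-hydride elimination towards the ring CH2 (C5) to give the 2-methyl enone, while C10, which has no α-hydrogen, is untouched.

Step 4
Reactants: 6 (R)-1,3-dimethyl-4-oxocyclohex-2-ene-1-carbaldehyde; 7 ethane-1,2-diol
Product: 8 (R)-4-(1,3-dioxolan-2-yl)-2,4-dimethylcyclohex-2-en-1-one
Conditions: pyridinium p-toluenesulfonate (cat.), benzene, reflux, Dean–Stark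
Reagents that add atoms: 7 ethane-1,2-diol OCCO
Why: Chemoselective acetalisation, the aldehyde reacting much faster than the conjugated α-substituted ketone; the dioxolane protects C9 and makes the C10 substituent the bulkier one for the next step.

Step 5
Reactants: 8 (R)-4-(1,3-dioxolan-2-yl)-2,4-dimethylcyclohex-2-en-1-one; 9 2-(2-bromoethyl)-2-methyl-1,3-dioxolane; 10 chlorotrimethylsilane; 11 benzyl chloromethyl ether
Product: 13 (2S,3S,4R)-2-[(benzyloxy)methyl]-4-(1,3-dioxolan-2-yl)-2,4-dimethyl-3-[2-(2-methyl-1,3-dioxolan-2-yl)ethyl]cyclohexan-1-one, via trimethylsilyl enol ether 12 (not isolated)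
Conditions: 9, Mg, THF, rt; CuBr·SMe2 (10 mol %), 10, THF, −78 → −30 °C; volatiles removed; MeLi, THF, 0 °C; then 11, HMPA, −78 → −20 °C
Reagents that add atoms: 9 2-(2-bromoethyl)-2-methyl-1,3-dioxolane BrCCC1(C)OCCO1; 11 benzyl chloromethyl ether ClCOCc1ccccc1; 10 chlorotrimethylsilane C[Si](C)(C)Cl (enters intermediate 12 only)
Why: Copper-catalysed, silyl-chloride-accelerated conjugate addition followed by regiospecific enolate alkylation: the Grignard reagent should enter C5 anti to the bulky dioxolanyl group on C10 (sets C5), and the lithium enolate released from 12 by MeLi should be alkylated at C4 anti to the new C5 chain (sets C4, CH2OBn equatorial).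

Step 6
Reactants: 13 (2S,3S,4R)-2-[(benzyloxy)methyl]-4-(1,3-dioxolan-2-yl)-2,4-dimethyl-3-[2-(2-methyl-1,3-dioxolan-2-yl)ethyl]cyclohexan-1-one
Product: 14 2-{(1R,2R,3S)-3-[(benzyloxy)methyl]-1,3-dimethyl-2-[2-(2-methyl-1,3-dioxolan-2-yl)ethyl]cyclohexyl}-1,3-dioxolane
Conditions: N2H4·H2O, KOH, diethylene glycol, 130 °C then 200 °C
Reagents that add atoms: none
Why: Wolff–Kishner (Huang–Minlon) reduction removes the C3 carbonyl that served only to activate ring A; both acetals, the benzyl ether and all three stereocenters (none is α to the carbonyl with a hydrogen) should survive hot base.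

Step 7
Reactants: 14 2-{(1R,2R,3S)-3-[(benzyloxy)methyl]-1,3-dimethyl-2-[2-(2-methyl-1,3-dioxolan-2-yl)ethyl]cyclohexyl}-1,3-dioxolane
Product: 15 (1R,2R,3S)-3-[(benzyloxy)methyl]-1,3-dimethyl-2-(3-oxobutyl)cyclohexane-1-carbaldehyde
Conditions: 1 M HCl, THF, 40 °C
Reagents that add atoms: water O
Why: Acid-catalysed acetal hydrolysis should unmask the C8 methyl ketone and the C9 aldehyde together; C10 is quaternary, so the aldehyde cannot epimerise.

Step 8
Reactants: 16 dimethyl (R)-2-methylsuccinate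
Product: 17 (R)-2-methylbutane-1,4-diol
Conditions: LiAlH4, THF, 0 °C → reflux
Reagents that add atoms: none
Why: Hydride reduction of both esters; the stereocenter (future C13) comes from the chiral pool and is no longer α to a carbonyl in the product.

Step 9
Reactants: 17 (R)-2-methylbutane-1,4-diol; 18 chlorotriisopropylsilane
Product: 19 (2R)-2-methyl-4-[(triisopropylsilyl)oxy]butan-1-ol
Conditions: 18 (1.0 equiv), imidazole, CH2Cl2, −20 → 0 °C
Reagents that add atoms: 18 chlorotriisopropylsilane CC(C)[Si](Cl)(C(C)C)C(C)C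
Why: Monosilylation in which the bulky silyl chloride should prefer the primary hydroxyl remote from the methyl branch over the β-branched one; the minor regioisomer is removed by chromatography.

Step 10
Reactants: 19 (2R)-2-methyl-4-[(triisopropylsilyl)oxy]butan-1-ol; 20 iodine
Product: 21 {[(3R)-4-iodo-3-methylbutyl]oxy}triisopropylsilane
Conditions: PPh3, imidazole, CH2Cl2, 0 °C → rt
Reagents that add atoms: 20 iodine II
Why: Appel-type iodination converts the remaining primary alcohol into the iodide by SN2 at CH2, leaving the adjacent stereocenter untouched.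

Step 11
Reactants: 21 {[(3R)-4-iodo-3-methylbutyl]oxy}triisopropylsilane; 22 diethyl [(phenylsulfonyl)methyl]phosphonate
Product: 23 diethyl {(3R)-3-methyl-1-(phenylsulfonyl)-5-[(triisopropylsilyl)oxy]pentyl}phosphonate (both epimers at C1)
Conditions: 22 (1.5 equiv), NaH, DMF, 0 → 60 °C
Reagents that add atoms: 22 diethyl [(phenylsulfonyl)methyl]phosphonate CCOP(=O)(OCC)CS(=O)(=O)c1ccccc1
Why: SN2 C-alkylation of the doubly stabilised sulfonyl phosphonate carbanion by the primary iodide; the new center α to sulfur is of no consequence because it becomes sp2 in the next step.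

Step 12
Reactants: 15 (1R,2R,3S)-3-[(benzyloxy)methyl]-1,3-dimethyl-2-(3-oxobutyl)cyclohexane-1-carbaldehyde; 23 diethyl {(3R)-3-methyl-1-(phenylsulfonyl)-5-[(triisopropylsilyl)oxy]pentyl}phosphonate
Product: 24 4-{(1S,2S,6R)-2-[(benzyloxy)methyl]-2,6-dimethyl-6-[(1E,4R)-4-methyl-2-(phenylsulfonyl)-6-[(triisopropylsilyl)oxy]hex-1-en-1-yl]cyclohexyl}butan-2-one
Conditions: 23 (1.3 equiv), NaH (1.2 equiv), THF, 0 °C; then 15, 0 → 50 °C
Reagents that add atoms: 23 diethyl {(3R)-3-methyl-1-(phenylsulfonyl)-5-[(triisopropylsilyl)oxy]pentyl}phosphonate CCOP(=O)(OCC)C(C[C@H](C)CCO[Si](C(C)C)(C(C)C)C(C)C)S(=O)(=O)c1ccccc1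
Why: Horner–Wadsworth–Emmons olefination in which the weakly basic phosphonate carbanion should add to the aldehyde rather than the methyl ketone and expel diethyl phosphate to give the vinyl sulfone, mainly E; any Z isomer leads to the same cyclisation product.

Step 13
Reactants: 24 4-{(1S,2S,6R)-2-[(benzyloxy)methyl]-2,6-dimethyl-6-[(1E,4R)-4-methyl-2-(phenylsulfonyl)-6-[(triisopropylsilyl)oxy]hex-1-en-1-yl]cyclohexyl}butan-2-one
Product: 25 (1S,2S,4aS,5S,8aR)-5-[(benzyloxy)methyl]-2,5,8a-trimethyl-1-{(3R)-3-methyl-1-(phenylsulfonyl)-5-[(triisopropylsilyl)oxy]pentyl}decahydronaphthalen-2-ol (epimers at the sulfonyl carbon C11)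
Conditions: SmI2 (3 equiv), MeOH (5 equiv), THF, −78 → −40 °C
Reagents that add atoms: none
Why: SmI2 transfers one electron to the methyl ketone to give a samarium ketyl at C8, which adds to C9, the β-carbon of the vinyl sulfone; the α-sulfonyl radical at C11 is then reduced by a second SmI2 and protonated by MeOH. The closest known reaction type is the SmI2-mediated ketyl–olefin (reductive carbonyl–alkene) cyclisation onto electron-poor alkenes. Ring B (C5–C6–C7–C8–C9–C10) closes in the 6-exo-trig mode. At C9 the C9=C11 bond should sit pseudo-equatorial on the chair-like forming ring, which must be trans-fused because C6 and C9 are already trans-diequatorial on ring A, so H9 ends axial and cis to H5; at C8 the bulky O–Sm group should take the pseudo-equatorial site, away from the axial C10 methyl and anti to the electron-poor alkene, which places the C8 methyl axial and the hydroxyl trans to C11, as is usual for ketyl–olefin closures onto electron-poor alkenes. The step needs C–C bond formation to outrun simple reduction and needs face selectivity at C8; the first should be secured by the strongly accepting vinyl sulfone at low temperature without HMPA, the second by the fixed ring-A chair with its axial C10 methyl.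

Step 14
Reactants: 25 (1S,2S,4aS,5S,8aR)-5-[(benzyloxy)methyl]-2,5,8a-trimethyl-1-{(3R)-3-methyl-1-(phenylsulfonyl)-5-[(triisopropylsilyl)oxy]pentyl}decahydronaphthalen-2-ol
Product: 26 (1S,2S,4aS,5S,8aR)-5-(hydroxymethyl)-2,5,8a-trimethyl-1-{(3S)-3-methyl-5-[(triisopropylsilyl)oxy]pentyl}decahydronaphthalen-2-ol
Conditions: Na, NH3(l), THF, −78 °C; then NH4Cl
Reagents that add atoms: none
Why: Dissolving-metal reduction should cleave the C11–S bond of the alkyl phenyl sulfone and the benzyl ether in one operation, while the triisopropylsilyl ether and the tertiary alcohol persist; C11 becomes CH2 and no stereocenter is touched.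

Step 15
Reactants: 26 (1S,2S,4aS,5S,8aR)-5-(hydroxymethyl)-2,5,8a-trimethyl-1-{(3S)-3-methyl-5-[(triisopropylsilyl)oxy]pentyl}decahydronaphthalen-2-ol; 27 angelic acid ((Z)-2-methylbut-2-enoic acid)
Product: 28 [(1S,4aR,5S,6S,8aS)-6-hydroxy-1,4a,6-trimethyl-5-{(3S)-3-methyl-5-[(triisopropylsilyl)oxy]pentyl}decahydronaphthalen-1-yl]methyl (2Z)-2-methylbut-2-enoate
Conditions: 27, 2,4,6-trichlorobenzoyl chloride, Et3N, toluene, rt; then 26, 80 °C
Reagents that add atoms: 27 angelic acid C/C=C(/C)C(=O)O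
Why: Yamaguchi esterification through the mixed anhydride, run without DMAP in warm toluene so that the Z double bond should not isomerise to the tiglate; only the primary (neopentyl) C18 hydroxyl should react, the tertiary C8 hydroxyl being inert.

Step 16
Reactants: 28 [(1S,4aR,5S,6S,8aS)-6-hydroxy-1,4a,6-trimethyl-5-{(3S)-3-methyl-5-[(triisopropylsilyl)oxy]pentyl}decahydronaphthalen-1-yl]methyl (2Z)-2-methylbut-2-enoate
Product: 29 [(1S,4aR,5S,6S,8aS)-6-hydroxy-5-[(3S)-5-hydroxy-3-methylpentyl]-1,4a,6-trimethyldecahydronaphthalen-1-yl]methyl (2Z)-2-methylbut-2-enoate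
Conditions: HF·pyridine, pyridine, THF, 0 °C → rt
Reagents that add atoms: none
Why: Fluoride-mediated cleavage of the silyl ether under buffered, non-basic conditions that should leave the angelate and the tertiary alcohol untouched.

Step 17
Reactants: 29 [(1S,4aR,5S,6S,8aS)-6-hydroxy-5-[(3S)-5-hydroxy-3-methylpentyl]-1,4a,6-trimethyldecahydronaphthalen-1-yl]methyl (2Z)-2-methylbut-2-enoate; 30 Meldrum's acid (2,2-dimethyl-1,3-dioxane-4,6-dione)
Product: 31 3-{[(3S)-5-[(1S,2S,4aS,5S,8aR)-2-hydroxy-2,5,8a-trimethyl-5-({[(2Z)-2-methylbut-2-enoyl]oxy}methyl)decahydronaphthalen-1-yl]-3-methylpentyl]oxy}-3-oxopropanoic acid (target, CNP0286290.1)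
Conditions: 30 (1.1 equiv), toluene, 90 °C
Reagents that add atoms: 30 Meldrum's acid CC1(C)OC(=O)CC(=O)O1
Why: Ring-opening acylation of the alcohol by Meldrum's acid with loss of acetone should give the malonic half ester directly at the unhindered primary C15 hydroxyl; the tertiary hydroxyl should not react.

**Compound list**

1 | 3-methylbut-3-en-2-one | CC(=O)C(C)=C | starting material
2 | triisopropylsilyl trifluoromethanesulfonate | CC(C)[Si](C(C)C)(C(C)C)OS(=O)(=O)C(F)(F)F | starting material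
3 | 3-methyl-2-[(triisopropylsilyl)oxy]buta-1,3-diene | C=C(C)C(=C)O[Si](C(C)C)(C(C)C)C(C)C | intermediate
4 | methacrolein (2-methylprop-2-enal) | CC(=C)C=O | starting material
5 | (R)-1,3-dimethyl-4-[(triisopropylsilyl)oxy]cyclohex-3-ene-1-carbaldehyde | CC1=C(O[Si](C(C)C)(C(C)C)C(C)C)CC[C@@](C)(C=O)C1 | intermediate
6 | (R)-1,3-dimethyl-4-oxocyclohex-2-ene-1-carbaldehyde | O=C1CC[C@@](C)(C=O)C=C1C | intermediate
7 | ethane-1,2-diol | OCCO | starting material
8 | (R)-4-(1,3-dioxolan-2-yl)-2,4-dimethylcyclohex-2-en-1-one | O=C1CC[C@@](C)(C2OCCO2)C=C1C | intermediate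
9 | 2-(2-bromoethyl)-2-methyl-1,3-dioxolane | BrCCC1(C)OCCO1 | starting material
10 | chlorotrimethylsilane | C[Si](C)(C)Cl | starting material
11 | benzyl chloromethyl ether | ClCOCc1ccccc1 | starting material
12 | trimethyl{[(3R,4R)-4-(1,3-dioxolan-2-yl)-2,4-dimethyl-3-[2-(2-methyl-1,3-dioxolan-2-yl)ethyl]cyclohex-1-en-1-yl]oxy}silane | CC1=C(O[Si](C)(C)C)CC[C@@](C)(C2OCCO2)[C@@H]1CCC1(C)OCCO1 | intermediate (not isolated)
13 | (2S,3S,4R)-2-[(benzyloxy)methyl]-4-(1,3-dioxolan-2-yl)-2,4-dimethyl-3-[2-(2-methyl-1,3-dioxolan-2-yl)ethyl]cyclohexan-1-one | c1ccccc1COC[C@@]1(C)C(=O)CC[C@@](C)(C2OCCO2)[C@@H]1CCC1(C)OCCO1 | intermediate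
14 | 2-{(1R,2R,3S)-3-[(benzyloxy)methyl]-1,3-dimethyl-2-[2-(2-methyl-1,3-dioxolan-2-yl)ethyl]cyclohexyl}-1,3-dioxolane | c1ccccc1COC[C@@]1(C)CCC[C@@](C)(C2OCCO2)[C@@H]1CCC1(C)OCCO1 | intermediate
15 | (1R,2R,3S)-3-[(benzyloxy)methyl]-1,3-dimethyl-2-(3-oxobutyl)cyclohexane-1-carbaldehyde | c1ccccc1COC[C@@]1(C)CCC[C@@](C)(C=O)[C@@H]1CCC(C)=O | intermediate
16 | dimethyl (R)-2-methylsuccinate | COC(=O)[C@H](C)CC(=O)OC | starting material
17 | (R)-2-methylbutane-1,4-diol | OC[C@H](C)CCO | intermediate
18 | chlorotriisopropylsilane | CC(C)[Si](Cl)(C(C)C)C(C)C | starting material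
19 | (2R)-2-methyl-4-[(triisopropylsilyl)oxy]butan-1-ol | OC[C@H](C)CCO[Si](C(C)C)(C(C)C)C(C)C | intermediate
20 | iodine | II | starting material
21 | {[(3R)-4-iodo-3-methylbutyl]oxy}triisopropylsilane | IC[C@H](C)CCO[Si](C(C)C)(C(C)C)C(C)C | intermediate
22 | diethyl [(phenylsulfonyl)methyl]phosphonate | CCOP(=O)(OCC)CS(=O)(=O)c1ccccc1 | starting material
23 | diethyl {(3R)-3-methyl-1-(phenylsulfonyl)-5-[(triisopropylsilyl)oxy]pentyl}phosphonate (C1 epimers) | CCOP(=O)(OCC)C(C[C@H](C)CCO[Si](C(C)C)(C(C)C)C(C)C)S(=O)(=O)c1ccccc1 | intermediate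
24 | 4-{(1S,2S,6R)-2-[(benzyloxy)methyl]-2,6-dimethyl-6-[(1E,4R)-4-methyl-2-(phenylsulfonyl)-6-[(triisopropylsilyl)oxy]hex-1-en-1-yl]cyclohexyl}butan-2-one | c1ccccc1COC[C@@]1(C)CCC[C@@](C)(/C=C(\C[C@H](C)CCO[Si](C(C)C)(C(C)C)C(C)C)S(=O)(=O)c2ccccc2)[C@@H]1CCC(C)=O | intermediate
25 | (1S,2S,4aS,5S,8aR)-5-[(benzyloxy)methyl]-2,5,8a-trimethyl-1-{(3R)-3-methyl-1-(phenylsulfonyl)-5-[(triisopropylsilyl)oxy]pentyl}decahydronaphthalen-2-ol (C11 epimers) | c1ccccc1COC[C@@]1(C)CCC[C@]2(C)[C@@H]1CC[C@](C)(O)[C@H]2C(C[C@H](C)CCO[Si](C(C)C)(C(C)C)C(C)C)S(=O)(=O)c1ccccc1 | intermediate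
26 | (1S,2S,4aS,5S,8aR)-5-(hydroxymethyl)-2,5,8a-trimethyl-1-{(3S)-3-methyl-5-[(triisopropylsilyl)oxy]pentyl}decahydronaphthalen-2-ol | OC[C@@]1(C)CCC[C@]2(C)[C@@H]1CC[C@](C)(O)[C@H]2CC[C@H](C)CCO[Si](C(C)C)(C(C)C)C(C)C | intermediate
27 | angelic acid ((Z)-2-methylbut-2-enoic acid) | C/C=C(/C)C(=O)O | starting material
28 | [(1S,4aR,5S,6S,8aS)-6-hydroxy-1,4a,6-trimethyl-5-{(3S)-3-methyl-5-[(triisopropylsilyl)oxy]pentyl}decahydronaphthalen-1-yl]methyl (2Z)-2-methylbut-2-enoate | C/C=C(/C)C(=O)OC[C@@]1(C)CCC[C@]2(C)[C@@H]1CC[C@](C)(O)[C@H]2CC[C@H](C)CCO[Si](C(C)C)(C(C)C)C(C)C | intermediate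
29 | [(1S,4aR,5S,6S,8aS)-6-hydroxy-5-[(3S)-5-hydroxy-3-methylpentyl]-1,4a,6-trimethyldecahydronaphthalen-1-yl]methyl (2Z)-2-methylbut-2-enoate | C/C=C(/C)C(=O)OC[C@@]1(C)CCC[C@]2(C)[C@@H]1CC[C@](C)(O)[C@H]2CC[C@H](C)CCO | intermediate
30 | Meldrum's acid (2,2-dimethyl-1,3-dioxane-4,6-dione) | CC1(C)OC(=O)CC(=O)O1 | starting material
31 | 3-{[(3S)-5-[(1S,2S,4aS,5S,8aR)-2-hydroxy-2,5,8a-trimethyl-5-({[(2Z)-2-methylbut-2-enoyl]oxy}methyl)decahydronaphthalen-1-yl]-3-methylpentyl]oxy}-3-oxopropanoic acid | C/C=C(/C)C(=O)OC[C@@]1(C)CCC[C@]2(C)[C@@H]1CC[C@](C)(O)[C@H]2CC[C@H](C)CCOC(=O)CC(=O)O | target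

**Step count.** Total: 17 steps. Longest linear sequence: 13 steps (steps 1–7, then 12–17); the side-chain branch (steps 8–11) joins at step 12.

**Steps most likely to fail, with fallbacks**

1. Step 13 (key step). Electron transfer may end in simple reduction (ketone to carbinol, or conjugate reduction of the vinyl sulfone) before the C8–C9 bond forms. Alternatively the ketyl may add through the chair with the C8 methyl equatorial, eroding facial control at C8. The fallback sets out from 24 and generates the C8 radical by hydrogen-atom transfer instead of by a reducing metal. Soft enolisation (Et3SiOTf, Et3N, CH2Cl2, 0 °C) should give the triethylsilyl enol ether F1; either enol ether regioisomer leads to the same C8 radical. Fe(acac)3, PhSiH3, EtOH, 60 °C should then deliver a hydrogen atom to the enol ether, and the resulting α-silyloxy radical should close the same C8–C9 bond by Giese addition to the vinyl sulfone, with the bulky silyloxy group equatorial, giving the tertiary silyl ether F2. Pyridinium p-toluenesulfonate in MeOH should remove the tertiary triethylsilyl group in the presence of the primary triisopropylsilyl ether, and the route is rejoined at 25.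

2. Step 5. The hindered, fully substituted lithium enolate may be alkylated on oxygen by the hard chloromethyl ether, or be quenched by proton transfer, instead of forming the C4–C18 bond. The fallback sets out from 12, here worked up and isolated, and replaces the SN2 alkylation by an aldol reaction. MeLi (THF, 0 °C) followed by gaseous formaldehyde from cracked paraformaldehyde (−78 °C) should add the one-carbon unit, again anti to the C5 chain, to give the β-hydroxy ketone F3. O-Benzylation under neutral conditions (2-benzyloxy-1-methylpyridinium triflate, MgO, PhCF3, 85 °C) returns to 13.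

3. Step 12. Addition of the α-branched phosphonate carbanion to the neopentyl aldehyde may be slow and reversible, so that the olefination stalls. The fallback sets out from 15 and joins the fragments after ring closure instead of before. Olefination with the unbranched phosphonate 22 (LiCl, DBU, MeCN, rt) should give the (E)-vinyl sulfone F4. The same SmI2/MeOH ketyl–olefin closure then forms the C8–C9 bond and should give the hydroxy sulfone F5. Double deprotonation (n-BuLi, 2.2 equiv, THF–HMPA, −78 °C) and alkylation of the α-sulfonyl carbanion with iodide 21 returns to 25.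

**Further compounds**

F1 | step 13 | {[(2Z)-4-{(1S,2S,6R)-2-[(benzyloxy)methyl]-2,6-dimethyl-6-[(1E,4R)-4-methyl-2-(phenylsulfonyl)-6-[(triisopropylsilyl)oxy]hex-1-en-1-yl]cyclohexyl}but-2-en-2-yl]oxy}triethylsilane | c1ccccc1COC[C@@]1(C)CCC[C@@](C)(/C=C(\C[C@H](C)CCO[Si](C(C)C)(C(C)C)C(C)C)S(=O)(=O)c2ccccc2)[C@@H]1C/C=C(/C)O[Si](CC)(CC)CC
F2 | step 13 | {[(1S,2S,4aS,5S,8aR)-5-[(benzyloxy)methyl]-2,5,8a-trimethyl-1-{(3R)-3-methyl-1-(phenylsulfonyl)-5-[(triisopropylsilyl)oxy]pentyl}decahydronaphthalen-2-yl]oxy}triethylsilane | c1ccccc1COC[C@@]1(C)CCC[C@]2(C)[C@@H]1CC[C@](C)(O[Si](CC)(CC)CC)[C@H]2C(C[C@H](C)CCO[Si](C(C)C)(C(C)C)C(C)C)S(=O)(=O)c1ccccc1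
F3 | step 5 | (2S,3S,4R)-4-(1,3-dioxolan-2-yl)-2-(hydroxymethyl)-2,4-dimethyl-3-[2-(2-methyl-1,3-dioxolan-2-yl)ethyl]cyclohexan-1-one | OC[C@@]1(C)C(=O)CC[C@@](C)(C2OCCO2)[C@@H]1CCC1(C)OCCO1
F4 | step 12 | 4-{(1S,2S,6R)-2-[(benzyloxy)methyl]-2,6-dimethyl-6-[(E)-2-(phenylsulfonyl)ethenyl]cyclohexyl}butan-2-one | c1ccccc1COC[C@@]1(C)CCC[C@@](C)(/C=C/S(=O)(=O)c2ccccc2)[C@@H]1CCC(C)=O
F5 | step 12 | (1S,2S,4aS,5S,8aR)-5-[(benzyloxy)methyl]-2,5,8a-trimethyl-1-[(phenylsulfonyl)methyl]decahydronaphthalen-2-ol | c1ccccc1COC[C@@]1(C)CCC[C@]2(C)[C@@H]1CC[C@](C)(O)[C@H]2CS(=O)(=O)c1ccccc1
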